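## The problem

The target 19 joins two C10 units through a single sp3–sp2 bond: C4 of a tetralin (ring A aromatic, ring B saturated) carries a 4-hydroxy-5-methoxynaphthalen-1-yl group (rings C and D), and this bond is wedged between the C5 methoxy group of ring A and the peri C8' hydrogen of ring D. Ring B holds the only two stereocentres, the benzylic carbinol C1 (S) and the diaryl-type methine C4 (S); they are cis but 1,4-related, so no chelate or neighbouring-group effect links them. C1 can be set by reagent control from a ketone and, once it carries a bulky pseudoaxial protecting group, can bias the two faces of a C3=C4 double bond, whereas C4 has no functional handle, cannot be corrected once made and is a poor source of control for C1. The benzylic C1–O bond ionises or eliminates under acid, the doubly benzylic C4–H is open to oxidants and radicals, and the free peri-methoxynaphthol is air-sensitive, so the phenol should appear late and strong acid is to be avoided. The enabling feature lies in the naphthalene: C1' (attachment) and C4' (C–OH) are para on ring C, and the C5' methoxy group on ring D is peri to the hydroxyl. C1'–C2'–C3'–C4' therefore maps onto a furan with the tetralinyl group at one α-carbon and oxygen at the other, and C4a'/C8a' with the C5' methoxy group onto 3-methoxybenzyne 15, so the naphthol can be assembled last around an existing C4 stereocentre.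

## Retrosynthesis

**19 from 18 (O–Si).** The benzylic hydroxyl is unmasked in the last step. Carrying it as a triisopropylsilyl ether keeps the C1–O bond from ionising in every earlier step, and the same bulky group serves as the stereocontrol element for C4. The forward reaction only has to cleave a Si–O bond without acid.

**18 from 17 (C4'–O put back).** The naphthol 18 is read as the reduced form of the para-quinol 17. Adding this oxygen in the retro direction turns ring C into a cycloaddition retron, because the quaternary quinol carbon is the bridgehead of an oxygen-bridged adduct. The forward step is a two-electron reduction that expels the tertiary hydroxyl and is driven by aromatisation. The quinol stereocentre need not be controlled.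

**17 from 13 and 14 (C1'–C8a' and C4'–C4a').** Both bonds that fuse ring C to ring D are cut, leading to the 5-tetralinyl-2-siloxyfuran 13 and the aryne precursor 14, by way of aryne 15 and the bridged ketal 16. The neighbouring cut, C4–C1', would need a separately made 1,4,5-trisubstituted naphthalene and a stereocontrolled sp3–sp2 coupling at a hindered secondary benzylic carbon. The aryne cut places OH, OMe and the tetralinyl group by polarity and sterics alone. The forward reaction must be regioselective across the aryne and must leave C1 and C4 untouched.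

**13 from 12 from 10 (O–Si, then C–O at the furan).** The siloxyfuran 13 is the silyl dienolate of butenolide 12, which comes from ipso-oxidation of the 2-silylfuran 10. The trimethylsilyl group marks the carbon to be oxygenated and lets the heterocycle pass through the organometallic and hydrogenation steps as a robust furan. The labile 2-oxygenated furan then exists for one step only.

**10 from 9 (C4–H and C3–H).** C4 is created by hydrogenating the ring B alkene of 9. Substitution at an sp3 carbon would offer no dependable facial control, whereas a flat dihydronaphthalene with a pseudoaxial silyloxy group at C1 has two clearly different faces. The forward step must add hydrogen anti to the silyloxy group, which places the furyl group cis to the C1 oxygen.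

**9 from 5 and 6 (C4–C2 of the furan).** An sp2–sp2 cross-coupling joins the enol triflate 5 and the metalated silylfuran made from 6 (7, then 8). Organometallic addition to ketone 4 followed by dehydration would need acid next to the labile C1–O bond, which the neutral coupling avoids. The forward step must tolerate a hindered triflate peri to OMe and must not eliminate the homoallylic silyloxy group.

**5 from 4 from 3 (C4–OTf, then C4=O).** The triflate comes from ketone 4, and the ketone from benzylic oxidation of 3. The C5 methoxy group, ortho to C4a and meta to C8a, should direct an electron-transfer oxidant to the C4 methylene and away from C1–H. This takes a 1,4-dioxygenated tetralin back to a mono-oxygenated one.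

**3 from 2 from 1 (O–Si, then C1–H).** The silyl ether 3 comes from carbinol 2, which is traced to an oxazaborolidine-catalysed reduction of the purchasable 5-methoxy-1-tetralone 1. Ring A, ring B and the methoxy group peri to C4 are thus bought. Building ring B by cycloaddition from a benzaldehyde would add an ester that must later be excised.

## Roads not taken

Alternative 1: The cut is at the C4 methine, which would be assembled in one palladium–carbene event from three pieces: 1-bromo-2-iodo-3-methoxybenzene A1, the 4-(benzyloxy)-5-methoxynaphthalene-1-carbaldehyde N-tosylhydrazone A2 and 3,3-diethoxypropyne A3. With Pd2(dba)3, a chiral phosphine, CuI and LiOtBu, zerovalent palladium would insert into the C–I bond of A1 and take up the carbene from A2. Aryl migration (C4–C4a) and alkynyl transfer from A3 with reductive elimination (C3–C4) would then give the diaryl propargyl methine A4.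
- Merits: it is highly convergent, forms two bonds at C4 in one step, sets C4 by catalyst control and brings the naphthalene in ready-made.
- Weak points: a 2,6-disubstituted aryl group must migrate onto a palladium carbene that already carries a peri-substituted naphthyl group. Enantiocontrol of such an insertion is not an established reaction type. The methine of A4 is doubly benzylic and propargylic, so LiOtBu can erase the stereocentre by propargyl–allenyl isomerisation. Ring B is still open in A4, so alkyne reduction beside an aryl bromide, acetal hydrolysis and an aryl-metal ring closure onto an aldehyde follow, and C1 is then set late under weak 1,4-induction.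
- Comparison: this road is better in convergence and in making C4 by catalysis. The chosen plan sets against it that every C–C bond comes from an established reaction class, that C1 is fixed first by a reliable ketone reduction, and that C4 never sits next to an alkyne under base.

Alternative 2: The cut is through ring A. The acyclic 1,7-diyne A5 (siloxyalkyne at one end, terminal alkyne at the other, both stereocentres in the tether) and acetylene A6 would be cyclotrimerised with RhCl(PPh3)3 to the tetralin A7, forming C4a–C8a, C5–C6 and C7–C8 and closing ring A and ring B together.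
- Merits: it is atom-economical, and the tether fixes the position of the C5 oxygen.
- Weak points: both stereocentres and the complete naphthalene must already be present in the open chain of A5, where C1 and C4 have no ring to relay stereochemistry. The C4–H of A5 is propargylic and benzylic and can scramble. The siloxyalkyne is fragile, and cross-trimerisation with gaseous A6 competes with diyne oligomerisation. Afterwards the aryl silyl ether of A7 must be exchanged for a methyl ether and two further protecting groups removed.
- Comparison: the key step is spent on a benzene ring that can be bought with the right substituents, while the hard part (C4 with its naphthyl group) must be solved beforehand. The chosen plan is weaker only in atom economy of ring formation. It gains by buying rings A and B and using its ring-forming step on the naphthol.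

Alternative 3: The cut is across ring B. Irradiation (about 365 nm) of 2-{[4-(benzyloxy)-5-methoxynaphthalen-1-yl]methyl}-3-methoxybenzaldehyde A8 with Ti(OiPr)4 and a chiral TADDOL-type diol would give the hydroxy-ortho-quinodimethane A9. This dienol adds methyl acrylate A10 to form C1–C2 and C3–C4 and deliver the all-cis ester A11.
- Merits: ring B and both stereocentres arise in one step, the cis-1,4 relationship follows from the dienol geometry, and the naphthalene enters intact.
- Weak points: the C2 ester of A11 must be removed (saponification, protection of the C1 hydroxyl, radical decarboxylation), with retro-aldol and dehydration risks at a β-hydroxy ester. Enantiocontrol in this photoreaction depends on a substrate pattern that A8 does not obviously offer, since its methoxy group flanks the methylene and not the aldehyde. The naphthalene chromophore competes for light. The 1,4,5-trisubstituted naphthalene part of A8 needs its own regiocontrolled synthesis.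
- Comparison: this road is better in step economy for the stereodiad (one step against steps 1 and 6 here). The chosen plan sets against it thermal, scalable stereo-defining steps of known sense, no traceless group to excise, and a naphthol built regioselectively from two simple pieces.

Key step: step 9

## Route

Remark: 1, 6 and 14 are taken as purchasable. 12 and 17 are carried as mixtures at the lactone and quinol carbons, which are planarised in steps 8 and 10. CIP descriptors at the ring B carbons change with the substituent, although the spatial arrangement is that of the target throughout.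

Step 1
Reactants: 1 5-methoxy-3,4-dihydronaphthalen-1(2H)-one
Product: 2 (1S)-5-methoxy-1,2,3,4-tetrahydronaphthalen-1-ol
Conditions: (R)-2-methyl-CBS-oxazaborolidine (10 mol %), BH3·SMe2, THF, −20 °C; MeOH quench
Reagents that add atoms: none
Why: Corey–Bakshi–Shibata reduction; the (R)-oxazaborolidine holds borane and the ketone so that hydride reaches one carbonyl face only, which for 1-tetralones (aryl as the large group) should give the (S)-carbinol and so sets C1.

Step 2
Reactants: 2 (1S)-5-methoxy-1,2,3,4-tetrahydronaphthalen-1-ol
Product: 3 triisopropyl{[(1S)-5-methoxy-1,2,3,4-tetrahydronaphthalen-1-yl]oxy}silane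
Conditions: TIPSOTf, 2,6-lutidine, CH2Cl2, 0 °C
Reagents that add atoms: triisopropylsilyl trifluoromethanesulfonate, CC(C)[Si](OS(=O)(=O)C(F)(F)F)(C(C)C)C(C)C
Why: Standard silylation of a secondary alcohol with a silyl triflate and a hindered base; the bulky group resists the mild acid and fluoride of later steps and enforces a pseudoaxial C1 substituent for step 6.

Step 3
Reactants: 3 triisopropyl{[(1S)-5-methoxy-1,2,3,4-tetrahydronaphthalen-1-yl]oxy}silane
Product: 4 (4S)-8-methoxy-4-(triisopropylsilyloxy)-3,4-dihydronaphthalen-1(2H)-one
Conditions: DDQ (2.5 equiv), 1,4-dioxane/H2O (9:1), rt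
Reagents that add atoms: water, O
Why: Quinone-mediated benzylic oxidation of an alkylanisole; electron transfer gives an arene radical cation with positive charge ortho and para to OMe, so the C4 methylene (on C4a, ortho) is activated while C1–H (on C8a, meta) is spared. Water traps the benzylic cation and a second oxidation gives the aryl ketone.

Step 4
Reactants: 4 (4S)-8-methoxy-4-(triisopropylsilyloxy)-3,4-dihydronaphthalen-1(2H)-one
Product: 5 (4S)-8-methoxy-4-(triisopropylsilyloxy)-3,4-dihydronaphthalen-1-yl trifluoromethanesulfonate
Conditions: KN(SiMe3)2, THF, −78 °C; PhNTf2, −78 to 0 °C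
Reagents that add atoms: N-phenylbis(trifluoromethanesulfonimide), O=S(=O)(N(c1ccccc1)S(=O)(=O)C(F)(F)F)C(F)(F)F
Why: Kinetic enolisation of the only α-methylene and O-triflation of the potassium enolate; the enolate has no β-leaving group, so the silyloxy group two carbons further on is not expelled at low temperature.

Step 5
Reactants: 5 (4S)-8-methoxy-4-(triisopropylsilyloxy)-3,4-dihydronaphthalen-1-yl trifluoromethanesulfonate; 6 2-(trimethylsilyl)furan
Product: 9 triisopropyl({(1S)-5-methoxy-4-[5-(trimethylsilyl)furan-2-yl]-1,2-dihydronaphthalen-1-yl}oxy)silane, via 5-lithio-2-(trimethylsilyl)furan 7 (not isolated), via chloro[5-(trimethylsilyl)furan-2-yl]zinc 8 (not isolated)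
Conditions: 6, n-BuLi, THF, 0 °C; ZnCl2, 0 °C to rt; then 5, Pd(PPh3)4 (5 mol %), THF, 50 °C
Reagents that add atoms: none
Why: Negishi cross-coupling; 6 is lithiated at its free α-position, transmetalated to zinc and coupled with the enol triflate under zerovalent palladium catalysis. The neutral organozinc leaves the homoallylic silyl ether in place.

Step 6
Reactants: 9 triisopropyl({(1S)-5-methoxy-4-[5-(trimethylsilyl)furan-2-yl]-1,2-dihydronaphthalen-1-yl}oxy)silane
Product: 10 triisopropyl({(1S,4R)-5-methoxy-4-[5-(trimethylsilyl)furan-2-yl]-1,2,3,4-tetrahydronaphthalen-1-yl}oxy)silane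
Conditions: H2 (1 atm), 10% Pd/C, EtOAc, Et3N (trace), rt
Reagents that add atoms: none
Why: Heterogeneous syn-hydrogenation of a trisubstituted styrenyl alkene; the C1 silyloxy group is pseudoaxial (it avoids the peri C8–H) and blocks its face, so hydrogen should add to C3 and C4 from the opposite face and leave the furyl group cis to the C1 oxygen, which sets C4. The trace of amine suppresses acid-induced loss of silanol.

Step 7
Reactants: 10 triisopropyl({(1S,4R)-5-methoxy-4-[5-(trimethylsilyl)furan-2-yl]-1,2,3,4-tetrahydronaphthalen-1-yl}oxy)silane
Product: 12 5-[(1R,4S)-8-methoxy-4-(triisopropylsilyloxy)-1,2,3,4-tetrahydronaphthalen-1-yl]furan-2(5H)-one, via trimethylsilyloxyfuran 11 (not isolated)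
Conditions: AcOOH (in AcOH), NaOAc, CH2Cl2, 0 °C to rt
Reagents that add atoms: peracetic acid, CC(=O)OO
Why: Peracid ipso-oxidation of a 2-trimethylsilylfuran to a butenolide; the peracid epoxidises the silyl-bearing double bond, a 1,2-shift of silicon from carbon to oxygen gives siloxyfuran 11, and protodesilylation by acetic acid leaves the carbonyl at the former C–Si carbon. The lactone stereocentre and any β,γ-unsaturated isomer are of no consequence because step 8 planarises that carbon.

Step 8
Reactants: 12 5-[(1R,4S)-8-methoxy-4-(triisopropylsilyloxy)-1,2,3,4-tetrahydronaphthalen-1-yl]furan-2(5H)-one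
Product: 13 triisopropyl({(1S,4R)-5-methoxy-4-[5-(triisopropylsilyloxy)furan-2-yl]-1,2,3,4-tetrahydronaphthalen-1-yl}oxy)silane
Conditions: TIPSOTf, Et3N, CH2Cl2, 0 °C
Reagents that add atoms: triisopropylsilyl trifluoromethanesulfonate, CC(C)[Si](OS(=O)(=O)C(F)(F)F)(C(C)C)C(C)C
Why: Soft enolisation of a butenolide; O-silylation by the silyl triflate and γ-deprotonation by the amine give the aromatic 2-siloxyfuran, a cyclic silyl dienolate. The triisopropylsilyl derivative is robust enough to be filtered and used directly.

Step 9
Reactants: 13 triisopropyl({(1S,4R)-5-methoxy-4-[5-(triisopropylsilyloxy)furan-2-yl]-1,2,3,4-tetrahydronaphthalen-1-yl}oxy)silane; 14 2-methoxy-6-(trimethylsilyl)phenyl trifluoromethanesulfonate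
Product: 17 4-hydroxy-8-methoxy-4-[(1R,4S)-8-methoxy-4-(triisopropylsilyloxy)-1,2,3,4-tetrahydronaphthalen-1-yl]naphthalen-1(4H)-one, via 3-methoxybenzyne 15 (not isolated), via bridged silyl ketal 16 (not isolated)
Conditions: 14 (1.5 equiv, slow addition), CsF (3 equiv), MeCN, rt; aq. NH4Cl
Reagents that add atoms: none
Why: CsF strips the trimethylsilyl group from 14 with loss of triflate to release aryne 15, in which the σ-withdrawing methoxy group makes the ring carbon meta to it the preferred site of attack, because the developing aryl anion then sits next to the oxygen-bearing carbon. Siloxyfuran 13 behaves as a cyclic silyl dienolate that is most nucleophilic at C5, the carbon carrying the tetralinyl group, so C5 joins the meta carbon (C1'–C8a') while the siloxy-bearing C2 joins the carbon next to OMe (C4'–C4a') in an asynchronous [4+2] addition. Ring C is thus closed by cycloaddition of the furan diene across the aryne, a six-membered ring formed from two components and not by cyclisation of a tether. The closest known reaction type is the Diels–Alder reaction of furans, 2-alkoxyfurans included, with arynes generated from ortho-silylaryl triflates, whose oxygen-bridged adducts open to 1-naphthol derivatives. Excess fluoride then removes the bridgehead silyl group of 16, and the hemiketal alkoxide opens the oxygen bridge to a ketone and a tertiary alkoxide, which on work-up is para-quinol 17 with its carbonyl peri to OMe. The only new sp3 centre, the quinol carbon, forms without control and is erased in step 10, and the neutral room-temperature conditions leave C1 and C4 of the tetralin untouched. The selectivity required is regiochemical, across the aryne, and it is secured by the polarity match of aryne and dienolate, reinforced by the bulky tetralinyl group staying clear of the methoxy-flanked terminus. Should bond formation be fully stepwise (arylation at C5, then capture of the aryl anion at the lactone-type carbon), the same constitution results.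

Step 10
Reactants: 17 4-hydroxy-8-methoxy-4-[(1R,4S)-8-methoxy-4-(triisopropylsilyloxy)-1,2,3,4-tetrahydronaphthalen-1-yl]naphthalen-1(4H)-one
Product: 18 8-methoxy-4-[(1S,4S)-8-methoxy-4-(triisopropylsilyloxy)-1,2,3,4-tetrahydronaphthalen-1-yl]naphthalen-1-ol
Conditions: Zn dust, AcOH/THF, rt, under argon
Reagents that add atoms: none
Why: Reductive aromatisation of a para-quinol by a dissolving metal; two-electron reduction of the dienone with loss of the protonated tertiary hydroxyl gives the naphthol, driven by aromatisation. The quinol stereocentre disappears and the triisopropylsilyl ether tolerates acetic acid at room temperature.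

Step 11
Reactants: 18 8-methoxy-4-[(1S,4S)-8-methoxy-4-(triisopropylsilyloxy)-1,2,3,4-tetrahydronaphthalen-1-yl]naphthalen-1-ol
Product: 19 (1S,4S)-4-(4-hydroxy-5-methoxynaphthalen-1-yl)-5-methoxy-1,2,3,4-tetrahydronaphthalen-1-ol
Conditions: Bu4NF, THF, rt to 40 °C, under argon; aq. NH4Cl
Reagents that add atoms: none
Why: Fluoride cleavage of a silyl ether, driven by the Si–F bond; the non-acidic conditions leave the benzylic C1–O bond and its configuration untouched.

## Compound list

1 | 5-methoxy-3,4-dihydronaphthalen-1(2H)-one (5-methoxy-1-tetralone) | COc1cccc2c1CCCC2=O | starting material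
2 | (1S)-5-methoxy-1,2,3,4-tetrahydronaphthalen-1-ol | COc1cccc2c1CCC[C@@H]2O | intermediate
3 | triisopropyl{[(1S)-5-methoxy-1,2,3,4-tetrahydronaphthalen-1-yl]oxy}silane | COc1cccc2c1CCC[C@@H]2O[Si](C(C)C)(C(C)C)C(C)C | intermediate
4 | (4S)-8-methoxy-4-(triisopropylsilyloxy)-3,4-dihydronaphthalen-1(2H)-one | COc1cccc2c1C(=O)CC[C@@H]2O[Si](C(C)C)(C(C)C)C(C)C | intermediate
5 | (4S)-8-methoxy-4-(triisopropylsilyloxy)-3,4-dihydronaphthalen-1-yl trifluoromethanesulfonate | COc1cccc2c1C(OS(=O)(=O)C(F)(F)F)=CC[C@@H]2O[Si](C(C)C)(C(C)C)C(C)C | intermediate
6 | 2-(trimethylsilyl)furan | C[Si](C)(C)c1ccco1 | starting material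
7 | 5-lithio-2-(trimethylsilyl)furan | [Li]c1ccc([Si](C)(C)C)o1 | intermediate (not isolated)
8 | chloro[5-(trimethylsilyl)furan-2-yl]zinc | Cl[Zn]c1ccc([Si](C)(C)C)o1 | intermediate (not isolated)
9 | triisopropyl({(1S)-5-methoxy-4-[5-(trimethylsilyl)furan-2-yl]-1,2-dihydronaphthalen-1-yl}oxy)silane | COc1cccc2c1C(c1ccc([Si](C)(C)C)o1)=CC[C@@H]2O[Si](C(C)C)(C(C)C)C(C)C | intermediate
10 | triisopropyl({(1S,4R)-5-methoxy-4-[5-(trimethylsilyl)furan-2-yl]-1,2,3,4-tetrahydronaphthalen-1-yl}oxy)silane (cis) | COc1cccc2c1[C@H](c1ccc([Si](C)(C)C)o1)CC[C@@H]2O[Si](C(C)C)(C(C)C)C(C)C | intermediate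
11 | triisopropyl({(1S,4R)-5-methoxy-4-[5-(trimethylsilyloxy)furan-2-yl]-1,2,3,4-tetrahydronaphthalen-1-yl}oxy)silane | COc1cccc2c1[C@H](c1ccc(O[Si](C)(C)C)o1)CC[C@@H]2O[Si](C(C)C)(C(C)C)C(C)C | intermediate (not isolated)
12 | 5-[(1R,4S)-8-methoxy-4-(triisopropylsilyloxy)-1,2,3,4-tetrahydronaphthalen-1-yl]furan-2(5H)-one (lactone carbon unassigned) | COc1cccc2c1[C@H](C1OC(=O)C=C1)CC[C@@H]2O[Si](C(C)C)(C(C)C)C(C)C | intermediate
13 | triisopropyl({(1S,4R)-5-methoxy-4-[5-(triisopropylsilyloxy)furan-2-yl]-1,2,3,4-tetrahydronaphthalen-1-yl}oxy)silane | COc1cccc2c1[C@H](c1ccc(O[Si](C(C)C)(C(C)C)C(C)C)o1)CC[C@@H]2O[Si](C(C)C)(C(C)C)C(C)C | intermediate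
14 | 2-methoxy-6-(trimethylsilyl)phenyl trifluoromethanesulfonate | COc1cccc([Si](C)(C)C)c1OS(=O)(=O)C(F)(F)F | starting material
15 | 3-methoxybenzyne (1-methoxy-2,3-didehydrobenzene) | COC1=CC=CC#C1 | intermediate (not isolated)
16 | 8-methoxy-4-[(1R,4S)-8-methoxy-4-(triisopropylsilyloxy)-1,2,3,4-tetrahydronaphthalen-1-yl]-1-(triisopropylsilyloxy)-1,4-dihydro-1,4-epoxynaphthalene (bridgeheads unassigned) | COc1cccc2c1[C@H](C13C=CC(O[Si](C(C)C)(C(C)C)C(C)C)(O1)c1c(OC)cccc13)CC[C@@H]2O[Si](C(C)C)(C(C)C)C(C)C | intermediate (not isolated)
17 | 4-hydroxy-8-methoxy-4-[(1R,4S)-8-methoxy-4-(triisopropylsilyloxy)-1,2,3,4-tetrahydronaphthalen-1-yl]naphthalen-1(4H)-one (quinol carbon unassigned) | COc1cccc2c1[C@H](C1(O)C=CC(=O)c3c(OC)cccc31)CC[C@@H]2O[Si](C(C)C)(C(C)C)C(C)C | intermediate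
18 | 8-methoxy-4-[(1S,4S)-8-methoxy-4-(triisopropylsilyloxy)-1,2,3,4-tetrahydronaphthalen-1-yl]naphthalen-1-ol | COc1cccc2c1[C@H](c1ccc(O)c3c(OC)cccc13)CC[C@@H]2O[Si](C(C)C)(C(C)C)C(C)C | intermediate
19 | (1S,4S)-4-(4-hydroxy-5-methoxynaphthalen-1-yl)-5-methoxy-1,2,3,4-tetrahydronaphthalen-1-ol | COc1cccc2c1[C@H](c1ccc(O)c3c(OC)cccc13)CC[C@@H]2O | target

## Step count and risks

Total step count: 11. Longest linear sequence: 11 steps (1 to 19); 6 and 14 are purchased and enter in steps 5 and 9.

**Step 9 (key step).**
- What may go wrong: regioselectivity may erode if the hindered furan C5 cannot reach the aryne terminus remote from OMe. Fluoride may desilylate the dienol ether of 13 faster than it generates the aryne, which would divert the free dienolate to protonation or α-arylation. The quinol alkoxide may be O-arylated by a second aryne.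
- Fallback (leaves the cycloaddition, known chemistry only; sets out from 5, returns at 18): the naphthalene partner is made on the side from purchasable 8-methoxynaphthalen-1-ol. NBS in MeCN should brominate para to the hydroxyl to give 4-bromo-8-methoxynaphthalen-1-ol F1. BnBr with K2CO3 in DMF gives 1-(benzyloxy)-4-bromo-8-methoxynaphthalene F2. Miyaura borylation (bis(pinacolato)diboron, KOAc, PdCl2(dppf), dioxane, 80 °C) gives 2-[4-(benzyloxy)-5-methoxynaphthalen-1-yl]-4,4,5,5-tetramethyl-1,3,2-dioxaborolane F3. Suzuki–Miyaura coupling of 5 with this boronate under Pd(PPh3)4 and K3PO4 in dioxane/water should give {[(1S)-4-[4-(benzyloxy)-5-methoxynaphthalen-1-yl]-5-methoxy-1,2-dihydronaphthalen-1-yl]oxy}triisopropylsilane F4. Hydrogenation over Pd/C would then saturate C3=C4 anti to the silyloxy group and remove the benzyl group, giving 18.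

**Step 6.**
- What may go wrong: facial discrimination may be insufficient if the furyl group, twisted by the peri methoxy group, shields both faces or if the silyloxy group is not held pseudoaxial. Over-reduction of the furan or loss of silanol with aromatisation may also compete.
- Fallback (hydroxyl-directed hydrogenation in the enantiomeric C1 series, then inversion of C1; sets out from 1, returns at 10): reduction of 1 with the (S)-oxazaborolidine gives (1R)-5-methoxy-1,2,3,4-tetrahydronaphthalen-1-ol F5. Steps 2 to 5 in this series give the (1R)-triisopropylsilyl ether F6, the (4R)-silyloxy ketone F7, the (4R)-enol triflate F8 and the (1R)-furyl diene silyl ether F9. Bu4NF buffered with AcOH at 0 °C frees the (1R)-furyl dienol F10 while the furyl–silicon bond should persist. [Ir(cod)(PCy3)(py)]PF6 and H2 in CH2Cl2 bind the homoallylic hydroxyl and deliver hydrogen to its own face, giving the trans-(1R,4R)-furyl tetralol F11, which has the C4 configuration of 10. A Mitsunobu reaction (PhCO2H, PPh3, diisopropyl azodicarboxylate) inverts C1 to the cis-(1S,4R)-benzoate F12. K2CO3 in MeOH gives the cis-(1S,4R)-furyl tetralol F13, and silylation as in step 2 returns 10.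

**Step 3.**
- What may go wrong: oxidation may occur at the wrong benzylic position (C1–H beside the silyloxy group). The benzylic cation may eliminate to a dihydronaphthalene and then aromatise with loss of silanol. The silyl ether may be lost to the acidic hydroquinone by-product.
- Fallback (functionalise C4 while C1 is still a ketone, then exchange the roles of the two oxygens; sets out from 1, returns at 4): radical bromination (NBS, AIBN, PhCF3, reflux) at the only benzylic methylene gives racemic 4-bromo-5-methoxy-3,4-dihydronaphthalen-1(2H)-one F14. KOAc in AcOH gives racemic 8-methoxy-4-oxo-1,2,3,4-tetrahydronaphthalen-1-yl acetate F15. The reduction of step 1 gives (4S)-4-hydroxy-8-methoxy-1,2,3,4-tetrahydronaphthalen-1-yl acetate F16, mixed at the acetate carbon, which does not matter. Silylation as in step 2 gives (4S)-8-methoxy-4-(triisopropylsilyloxy)-1,2,3,4-tetrahydronaphthalen-1-yl acetate F17. K2CO3 in MeOH gives (4S)-8-methoxy-4-(triisopropylsilyloxy)-1,2,3,4-tetrahydronaphthalen-1-ol F18, and MnO2 oxidises this benzylic alcohol to 4.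

**Step 10.**
- What may go wrong: C–C fragmentation (loss of the tetralinyl group as a benzylic radical from the reduced dienone) may compete with C–O cleavage. An acid-promoted 1,2-shift of the dienone–phenol type or over-reduction of the enone may also occur.
- Fallback (hydride reduction and dehydration in place of electron transfer; sets out from 17, returns at 18): NaBH4 with CeCl3·7H2O in MeOH (Luche reduction) reduces the carbonyl 1,2 to 5-methoxy-1-[(1R,4S)-8-methoxy-4-(triisopropylsilyloxy)-1,2,3,4-tetrahydronaphthalen-1-yl]-1,4-dihydronaphthalene-1,4-diol F19. Catalytic pyridinium p-toluenesulfonate then ionises the tertiary allylic–benzylic hydroxyl, and loss of the carbinol proton aromatises the ring to 18.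

## Further compounds

F1 | step 9 | 4-bromo-8-methoxynaphthalen-1-ol | COc1cccc2c(Br)ccc(O)c12
F2 | step 9 | 1-(benzyloxy)-4-bromo-8-methoxynaphthalene | COc1cccc2c(Br)ccc(OCc3ccccc3)c12
F3 | step 9 | 2-[4-(benzyloxy)-5-methoxynaphthalen-1-yl]-4,4,5,5-tetramethyl-1,3,2-dioxaborolane | COc1cccc2c(B3OC(C)(C)C(C)(C)O3)ccc(OCc3ccccc3)c12
F4 | step 9 | {[(1S)-4-[4-(benzyloxy)-5-methoxynaphthalen-1-yl]-5-methoxy-1,2-dihydronaphthalen-1-yl]oxy}triisopropylsilane | COc1cccc2c1C(c1ccc(OCc3ccccc3)c3c(OC)cccc13)=CC[C@@H]2O[Si](C(C)C)(C(C)C)C(C)C
F5 | step 6 | (1R)-5-methoxy-1,2,3,4-tetrahydronaphthalen-1-ol | COc1cccc2c1CCC[C@H]2O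
F6 | step 6 | triisopropyl{[(1R)-5-methoxy-1,2,3,4-tetrahydronaphthalen-1-yl]oxy}silane | COc1cccc2c1CCC[C@H]2O[Si](C(C)C)(C(C)C)C(C)C
F7 | step 6 | (4R)-8-methoxy-4-(triisopropylsilyloxy)-3,4-dihydronaphthalen-1(2H)-one | COc1cccc2c1C(=O)CC[C@H]2O[Si](C(C)C)(C(C)C)C(C)C
F8 | step 6 | (4R)-8-methoxy-4-(triisopropylsilyloxy)-3,4-dihydronaphthalen-1-yl trifluoromethanesulfonate | COc1cccc2c1C(OS(=O)(=O)C(F)(F)F)=CC[C@H]2O[Si](C(C)C)(C(C)C)C(C)C
F9 | step 6 | triisopropyl({(1R)-5-methoxy-4-[5-(trimethylsilyl)furan-2-yl]-1,2-dihydronaphthalen-1-yl}oxy)silane | COc1cccc2c1C(c1ccc([Si](C)(C)C)o1)=CC[C@H]2O[Si](C(C)C)(C(C)C)C(C)C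
F10 | step 6 | (1R)-5-methoxy-4-[5-(trimethylsilyl)furan-2-yl]-1,2-dihydronaphthalen-1-ol | COc1cccc2c1C(c1ccc([Si](C)(C)C)o1)=CC[C@H]2O
F11 | step 6 | (1R,4R)-5-methoxy-4-[5-(trimethylsilyl)furan-2-yl]-1,2,3,4-tetrahydronaphthalen-1-ol (trans) | COc1cccc2c1[C@H](c1ccc([Si](C)(C)C)o1)CC[C@H]2O
F12 | step 6 | (1S,4R)-5-methoxy-4-[5-(trimethylsilyl)furan-2-yl]-1,2,3,4-tetrahydronaphthalen-1-yl benzoate (cis) | COc1cccc2c1[C@H](c1ccc([Si](C)(C)C)o1)CC[C@@H]2OC(=O)c1ccccc1
F13 | step 6 | (1S,4R)-5-methoxy-4-[5-(trimethylsilyl)furan-2-yl]-1,2,3,4-tetrahydronaphthalen-1-ol (cis) | COc1cccc2c1[C@H](c1ccc([Si](C)(C)C)o1)CC[C@@H]2O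
F14 | step 3 | 4-bromo-5-methoxy-3,4-dihydronaphthalen-1(2H)-one (racemic) | COc1cccc2c1C(Br)CCC2=O
F15 | step 3 | 8-methoxy-4-oxo-1,2,3,4-tetrahydronaphthalen-1-yl acetate (racemic) | COc1cccc2c1C(OC(C)=O)CCC2=O
F16 | step 3 | (4S)-4-hydroxy-8-methoxy-1,2,3,4-tetrahydronaphthalen-1-yl acetate (acetate carbon unassigned) | COc1cccc2c1C(OC(C)=O)CC[C@@H]2O
F17 | step 3 | (4S)-8-methoxy-4-(triisopropylsilyloxy)-1,2,3,4-tetrahydronaphthalen-1-yl acetate (acetate carbon unassigned) | COc1cccc2c1C(OC(C)=O)CC[C@@H]2O[Si](C(C)C)(C(C)C)C(C)C
F18 | step 3 | (4S)-8-methoxy-4-(triisopropylsilyloxy)-1,2,3,4-tetrahydronaphthalen-1-ol (C1 unassigned) | COc1cccc2c1C(O)CC[C@@H]2O[Si](C(C)C)(C(C)C)C(C)C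
F19 | step 10 | 5-methoxy-1-[(1R,4S)-8-methoxy-4-(triisopropylsilyloxy)-1,2,3,4-tetrahydronaphthalen-1-yl]-1,4-dihydronaphthalene-1,4-diol (carbinol carbons unassigned) | COc1cccc2c1[C@H](C1(O)C=CC(O)c3c(OC)cccc31)CC[C@@H]2O[Si](C(C)C)(C(C)C)C(C)C
A1 | alternative 1 | 1-bromo-2-iodo-3-methoxybenzene | COc1cccc(Br)c1I
A2 | alternative 1 | N'-{[4-(benzyloxy)-5-methoxynaphthalen-1-yl]methylidene}-4-methylbenzenesulfonohydrazide | COc1cccc2c(C=NNS(=O)(=O)c3ccc(C)cc3)ccc(OCc3ccccc3)c12
A3 | alternative 1 | 3,3-diethoxyprop-1-yne | CCOC(C#C)OCC
A4 | alternative 1 | 4-(benzyloxy)-1-[(1S)-1-(2-bromo-6-methoxyphenyl)-4,4-diethoxybut-2-yn-1-yl]-5-methoxynaphthalene | COc1cccc(Br)c1[C@H](c1ccc(OCc2ccccc2)c2c(OC)cccc12)C#CC(OCC)OCC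
A5 | alternative 2 | tert-butyl({(3S,6S)-6-[4-(benzyloxy)-5-methoxynaphthalen-1-yl]-8-(triisopropylsilyloxy)octa-1,7-diyn-3-yl}oxy)dimethylsilane | CC(C)[Si](OC#C[C@H](c1ccc(OCc2ccccc2)c2c(OC)cccc12)CC[C@@H](C#C)O[Si](C)(C)C(C)(C)C)(C(C)C)C(C)C
A6 | alternative 2 | acetylene | C#C
A7 | alternative 2 | tert-butyl{[cis-4-[4-(benzyloxy)-5-methoxynaphthalen-1-yl]-5-(triisopropylsilyloxy)-1,2,3,4-tetrahydronaphthalen-1-yl]oxy}dimethylsilane (configuration as in the target) | CC(C)[Si](Oc1cccc2c1[C@H](c1ccc(OCc3ccccc3)c3c(OC)cccc13)CC[C@@H]2O[Si](C)(C)C(C)(C)C)(C(C)C)C(C)C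
A8 | alternative 3 | 2-{[4-(benzyloxy)-5-methoxynaphthalen-1-yl]methyl}-3-methoxybenzaldehyde | COc1cccc(C=O)c1Cc1ccc(OCc2ccccc2)c2c(OC)cccc12
A9 | alternative 3 | (6-{[4-(benzyloxy)-5-methoxynaphthalen-1-yl]methylidene}-5-methoxycyclohexa-2,4-dien-1-ylidene)methanol (hydroxy-ortho-quinodimethane, drawn as the free dienol, double-bond geometry unassigned) | COC1=CC=CC(=CO)C1=Cc1ccc(OCc2ccccc2)c2c(OC)cccc12
A10 | alternative 3 | methyl acrylate | C=CC(=O)OC
A11 | alternative 3 | methyl all-cis-4-[4-(benzyloxy)-5-methoxynaphthalen-1-yl]-1-hydroxy-5-methoxy-1,2,3,4-tetrahydronaphthalene-2-carboxylate (C1 and C4 as in the target) | COc1cccc2c1[C@H](c1ccc(OCc3ccccc3)c3c(OC)cccc13)C[C@H](C(=O)OC)[C@@H]2O
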